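Free starting material falls far faster than target rises: in the amber run at 0.625 d it reads 0.5% while target already stands at 22.0%.

the same everywhere: starting material 0.062 M
- amber: partner 0.031 M; run made earlier
- green: partner 0.12 M; run made earlier
- flask: partner 0.0620 M; time 15 d

| run | time / d | starting material / % | target / % |
|---|---|---|---|
| amber | 0.625 | 0.5 | 22.0 |
| amber | 1.67 | 0 | 35.0 |
| amber | 3.00 | 0.6 | 38.8 |
| amber | 5.00 | 0 | 40.9 |
| amber | 6.00 | 0.3 | 42.3 |
| amber | 10.0 | 0 | 41.4 |
| green | 1.67 | 0.7 | 70.1 |
| green | 3.00 | 0 | 73.2 |
| green | 5.00 | 0.1 | 75.3 |
| green | 6.00 | 0 | 76.5 |
| green | 8.00 | 0 | 76.5 |
| green | 10.0 | 0 | 76.3 |

(standard deviation of a reading: 0.5 percentage points)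

- the numbers in the tables scatter with a standard deviation of 0.5 percentage points
- a reading or a percentage of target counts all its forms, free or not
- the reaction counts as stopped when no species that holds the starting material changes by six tenths of a point or more over the second half of the time
- a reading of starting material is of its free form alone

- which holds at 15 d: what has brought the reaction to rest, or that it has not come to rest (forward and back rates have come level / it is still moving / all of the starting material has reacted)
- part of the starting material gone at 15 d
- the target standing at 15 d, as a percentage of the starting material charged

The lowest rung of the ladder therefore lies under a day: the charge leaves its free form and waits in some unseen held form. On the next rung, of days, target climbs, in the amber run from 22.0% to 38.8% by 3.00 d. The top rung is rest. From 6.00 d both runs stay flat within the scatter, and the flask's 15 d lies beyond that. Yet the plateaus fall short: amber reads 41.8% where its partner allows 50.0%, and green, with partner in excess, reads 76.4%. So held material seems to leave by a second path.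

Dividing the rate of that loss by the rate of capture removes time. Each unit of target then costs c/[B] of loss, where [B] is the partner pool still unused and c, a selectivity factor, is the pool at which capture and loss run level. Summed over a run: charge of starting material = target + c·ln(partner charge / pool left). Amber reads c = 0.0199 M and green 0.0291 M. Their mean, 0.0245 M, is the split constant carried on, a reading with that spread in it. Solved for the flask, it gives target 61.9%.

The forecast, reckoning the same way, says all of the starting material has reacted, conversion 100%, target 62%, seeing “the intermediate splitting between partner capture and a partner-independent loss”.

The flask gives all of the starting material has reacted, conversion >99.9%, target 61.6%.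

    partner → second intermediate (k = 0.150 h⁻¹)
    2 open intermediate → homo product (k = 1.00 M⁻¹ h⁻¹)
    open intermediate + second intermediate → target (k = 2.90 M⁻¹ h⁻¹)
    starting material → open intermediate (k = 0.530 h⁻¹)
    partner ⇌ dormant form (K = 0.260, k = 0.0430 h⁻¹)
    starting material + target ⇌ idle adduct, settled at all times (K = 530 M⁻¹)

Homo product is the loss and the main reason for the shortfall: this flask run without that step reaches 98.3% of target against 61.6%. That step goes with [open intermediate] squared, so c is an average over the run and no true constant, yet read back from this flask's result it is 0.0249 M, beside the carried 0.0245 M. For the neighbour charged with 0.15 M of partner, the carried c gives target 83.4%. The computed neighbour stands at 80.0%.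

The readings were generated by integration for an exercise; scatter was added.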